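common to all: pre-initiator 2.5 mol%
- noon: free monomer 1 mM; transfer agent 0.035 mM; run made earlier
- dawn: free monomer 1 mM; transfer agent 0.044 mM; run made earlier
- summer: free monomer 1 mM; transfer agent 0.057 mM; run made earlier
- epsilon: free monomer 1.0 mM; transfer agent 0.0300 mM; time 30 min
- gamma: free monomer 1.0 mM; transfer agent 0.0600 mM; time 30 min

| run | time / min | monomer in chains / % | free monomer / % |
|---|---|---|---|
| noon | 4.00 | 12.8 | 85.7 |
| noon | 8.00 | 15.2 | 85.8 |
| noon | 12.0 | 16.1 | 85.6 |
| noon | 15.0 | 15.0 | 85.6 |
| noon | 20.0 | 15.5 | 85.3 |
| dawn | 2.00 | 7.2 | 92.5 |
| dawn | 5.00 | 10.5 | 89.9 |
| dawn | 10.0 | 10.8 | 88.7 |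
| dawn | 15.0 | 11.4 | 89.4 |
| dawn | 20.0 | 10.2 | 89.5 |
| summer | 2.00 | 6.6 | 93.5 |
| summer | 5.00 | 8.1 | 91.2 |
| summer | 10.0 | 8.2 | 92.3 |
| summer | 15.0 | 9.1 | 90.9 |
| summer | 20.0 | 9.0 | 91.5 |

(scatter of a reading: 0.5 percentage points)

1. which of the two ends with the longer chains by the average number of monomer units in a chain (chains begun, living or dead) ("neither" if they lie within 10 %) (epsilon / gamma / neither)
2. average number of monomer units in a chain (chains begun, living or dead) at the end, epsilon
3. average number of monomer units in a chain (chains begun, living or dead) at the end, gamma

- the average divides the monomer in chains by the number of chains begun, living and dead together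
- the earlier runs do not show the number of chains; that part of a forecast is a guess

Epsilon and gamma differ in one charge, the transfer agent, and in each earlier run the readings stop moving well short of full consumption of free monomer, so I take the plateau as the end of both flasks, whose 30 min lies beyond the last reading at 20.0 min. No reading shows the chain count, so I guess one chain per pre-initiator, 0.0250 mM in both flasks, and the length is then the monomer in chains divided by that.

You can reach the plateau in two ways. The first takes the monomer in chains column and multiplies the mean plateau share by the charged agent, which gives 0.00541 mM for noon, 0.00472 mM for dawn and 0.00490 mM for summer. If that product is constant at its mean 0.00501 mM, epsilon reaches 16.7 % and gamma 8.35 %.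

The second way takes the free monomer column and supposes that each chain stops by consuming one transfer agent, so that free monomer and agent compete as the agent falls by 0.0250 mM. After subtracting the free monomer that begins the chains, ln[c(free monomer) before / c(free monomer) after] should then be proportional to ln[c(transfer agent) before / c(transfer agent) after]. The three runs give the factor as 0.104, 0.104 and 0.110, with mean 0.106. This reading is the selectivity factor, the logarithmic fall of free monomer per logarithmic fall of transfer agent. It puts epsilon at 0.194 mM and gamma at 0.0792 mM, that is 19.4 % and 7.92 %.

The two ways stand close for gamma and part for epsilon. The first way holds the agent at its charge, yet on my guess the chains take 83.3 % of epsilon's agent and 41.7 % of gamma's. Noon, with the lowest agent charge among the runs, also shows the largest product as read. I therefore commit to the second way, with lengths of 7.75 for epsilon and 3.17 for gamma.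

The forecast names epsilon, with 6.7 for epsilon (range 3.5 to 12) and 3.3 for gamma (range 1.5 to 6.5), so its epsilon is shorter than mine, and it says of its count: “Chain count is the guess.”

    free monomer + initiator → living end + monomer in chains (k = 3200 M⁻¹ s⁻¹)
    free monomer + living end → monomer in chains + living end, rate k2*[living end]*[free monomer] (k = 1500 M⁻¹ s⁻¹)
    living end + transfer agent → dead chain (kL = 14000 M⁻¹ s⁻¹)
    pre-initiator → initiator (k = 0.0140 s⁻¹)

Of the two flasks, epsilon ends longer, at 7.87 against 3.21 for gamma, which puts epsilon at 1.17 times the forecast. At 30.0 min epsilon holds 0.0250 mM of dead chain and 16.7 % of its transfer agent. Now take gamma with 0.15 mM of transfer agent: 0.106 and 0.0250 mM give 0.0437 mM of monomer in chains, or 4.37 %, and a length of 1.75. That flask gives 4.41 % and an average length of 1.76.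

(All runs are calculated with made-up constants; scatter was added.)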